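The route builds the central ring B around an oxygen that is already an aryl ether. In ring B, C1 (carrying the oxygen bound to the quinone) lies between C2 (O-aryl) and C6 (isopropyl), with C4 (OMe) para to it, so C1 and C3 stand in a 1,5-dicarbonyl relationship. In one operation, the methoxy-bearing carbon of a methoxyacetone enol silane adds to an aryloxymethyl 1-isopropylvinyl ketone and an aldol condensation follows. This forms C4–C5 and C2=C3 and closes the six-membered ring. Aromatisation through a silyl dienol ether and displacement of bromide from a regiodefined bromothymoquinone finish the molecule.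

Key step: step 6

Remark: ring A is the terminal aryl ether ring, ring B the central benzene ring and ring C the quinone; the bromoquinone needed carries bromine on the carbon next to the methyl-bearing carbon, and 4-methoxythymol is taken from thymol because partial methylation of thymohydroquinone would not reliably distinguish its two hydroxyls; the enol silane of methoxyacetone may contain its E isomer, which is of no consequence.

Step 1
Reactants: 1 thymol
Product: 2 4-bromothymol (4-bromo-2-isopropyl-5-methylphenol)
Conditions: NBS (1.0 equiv), MeCN, 0 °C → rt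
Reagents that add atoms: N-bromosuccinimide, O=C1CCC(=O)N1Br
Why: Electrophilic aromatic bromination of a phenol with NBS should go para to the hydroxyl, the least hindered activated position of thymol.

Step 2
Reactants: 2 4-bromothymol
Product: 3 4-methoxythymol (2-isopropyl-4-methoxy-5-methylphenol)
Conditions: NaOMe (6 equiv), CuI (15 mol%), DMF/MeOH, 110 °C; aq. HCl work-up
Reagents that add atoms: sodium methoxide, [Na+].[O-]C
Why: Copper-catalysed methoxylation of an aryl bromide (Ullmann-type ether synthesis) replaces bromine at the same carbon, so the free hydroxyl stays next to the isopropyl group without any selectivity question.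

Step 3
Reactants: 3 4-methoxythymol; 4 2-chloro-N-methoxy-N-methylacetamide
Product: 5 2-(2-isopropyl-4-methoxy-5-methylphenoxy)-N-methoxy-N-methylacetamide
Conditions: K2CO3, KI (cat.), DMF, 60 °C
Reagents that add atoms: none
Why: Williamson ether synthesis with an activated α-chloro amide under iodide (Finkelstein) catalysis should alkylate the phenoxide on oxygen despite the ortho isopropyl group.

Step 4
Reactants: 5 2-(2-isopropyl-4-methoxy-5-methylphenoxy)-N-methoxy-N-methylacetamide; 6 2-bromo-3-methylbut-1-ene
Product: 8 1-(2-isopropyl-4-methoxy-5-methylphenoxy)-4-methyl-3-methylidenepentan-2-one, via Grignard reagent 7 (not isolated)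
Conditions: 6, Mg, THF, 40 °C; then 5, THF, −20 → 0 °C; inverse quench into cold 1 M HCl
Reagents that add atoms: none
Why: In the Weinreb ketone synthesis the vinyl Grignard reagent adds once to give a stable magnesium chelate that collapses to the enone only on the acidic quench, which also protonates the released amine so that it cannot add to the new enone.

Step 5
Reactants: 9 methoxyacetone
Product: 10 (Z)-1-methoxy-2-(trimethylsilyloxy)prop-1-ene
Conditions: TMSCl, NaI, Et3N, MeCN, rt; pentane extraction, fractional distillation
Reagents that add atoms: chlorotrimethylsilane, C[Si](C)(C)Cl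
Why: Silyl enol ether formation under equilibrating conditions (iodotrimethylsilane made in the flask, amine base) should favour the more substituted, oxygen-stabilised double bond on the side of the more acidic methoxy-bearing CH2.

Step 6
Reactants: 8 1-(2-isopropyl-4-methoxy-5-methylphenoxy)-4-methyl-3-methylidenepentan-2-one; 10 (Z)-1-methoxy-2-(trimethylsilyloxy)prop-1-ene
Product: 13 2-(2-isopropyl-4-methoxy-5-methylphenoxy)-6-isopropyl-4-methoxy-3-methylcyclohex-2-en-1-one (racemic mixture of cis and trans isomers), via silyl enol ether adduct 11 (not isolated), via 1,5-diketone 12 (not isolated)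
Conditions: Sc(OTf)3 (10 mol%), 10 (1.4 equiv), CH2Cl2, −78 → −30 °C; then NaOMe (1 equiv), MeOH, −30 → 40 °C
Reagents that add atoms: none
Why: Sc(OTf)3 activates the chelating α-aryloxy enone 8, and the enol silane 10 adds through its methoxy-bearing carbon to the unsubstituted vinyl CH2 (Mukaiyama–Michael addition), which creates C4–C5 and passes silicon to the new enolate oxygen in 11. Methoxide then removes silicon to give 1,5-diketone 12; under these equilibrating conditions the most acidic α-carbon, the aryloxymethylene, adds to the methyl ketone and water is lost by E1cB, which creates C2=C3. The closest known reaction type is the Robinson annulation run as a Lewis-acid Michael addition followed by base-mediated aldol condensation. Ring B closes by a 6-(enolexo)-exo-trig aldol addition. The two new sp3 stereocentres (C4 and C6) form without control as a cis/trans mixture and are both erased in step 7. Two selectivities are needed: the donor regiochemistry is fixed by the position of the double bond in 10, and the sense of the aldol is secured by the higher acidity of the ArOCH2 protons and the open methyl ketone as acceptor, whereas the reverse closure would require the methyl carbon to attack a ketone flanked by the isopropyl-bearing carbon.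

Step 7
Reactants: 13 2-(2-isopropyl-4-methoxy-5-methylphenoxy)-6-isopropyl-4-methoxy-3-methylcyclohex-2-en-1-one
Product: 16 2-(2-isopropyl-4-methoxy-5-methylphenoxy)-6-isopropyl-4-methoxy-3-methylphenol, via silyl dienol ether 14 (not isolated), via aryl silyl ether 15 (not isolated)
Conditions: LiN(i-Pr)2, THF, −78 °C, then TMSCl; solvent exchange to CH2Cl2 (pentane filtration); DDQ (1.0 equiv), 2,6-lutidine, −40 → 0 °C; filtration; K2CO3 (cat.), MeOH, rt
Reagents that add atoms: none
Why: Kinetic deprotonation of the cyclohex-2-enone at the α' carbon C6 and O-silylation should give a 2-silyloxycyclohexa-1,3-diene, a dihydroarene from which DDQ removes hydride at C4 or C5 and then the neighbouring proton under lutidine buffering (quinone dehydrogenation of a silyl dienol ether), so ring B aromatises with its methoxy group in place because no acid is available to ionise the C4–OMe bond; mild methanolysis then frees the phenol.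

Step 8
Reactants: 3 4-methoxythymol
Product: 17 2-bromo-6-isopropyl-4-methoxy-3-methylphenol
Conditions: NBS (1.0 equiv), CH2Cl2, −20 → 0 °C
Reagents that add atoms: N-bromosuccinimide, O=C1CCC(=O)N1Br
Why: Electrophilic bromination should go ortho to the free hydroxyl (between OH and methyl), since the only other free position is activated only by the weaker ether donor and is crowded between isopropyl and methoxy.

Step 9
Reactants: 17 2-bromo-6-isopropyl-4-methoxy-3-methylphenol
Product: 18 3-bromo-5-isopropyl-2-methylcyclohexa-2,5-diene-1,4-dione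
Conditions: PhI(OAc)2 (1.1 equiv), MeCN/H2O, 0 °C
Reagents that add atoms: water, O
Why: Hypervalent-iodine oxidation of a p-methoxyphenol (oxidative demethylation) proceeds by ligand exchange at iodine, loss of iodobenzene, addition of water at the methoxy-bearing carbon and expulsion of methanol, which places bromine unambiguously next to the methyl-bearing carbon of the quinone.

Step 10
Reactants: 16 2-(2-isopropyl-4-methoxy-5-methylphenoxy)-6-isopropyl-4-methoxy-3-methylphenol; 18 3-bromo-5-isopropyl-2-methylcyclohexa-2,5-diene-1,4-dione
Product: 19 3-[2-(2-isopropyl-4-methoxy-5-methylphenoxy)-6-isopropyl-4-methoxy-3-methylphenoxy]-5-isopropyl-2-methylcyclohexa-2,5-diene-1,4-dione (target)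
Conditions: Cs2CO3 (1.2 equiv), 18 (1.3 equiv), MeCN, 0 °C → rt, Ar, dark
Reagents that add atoms: none
Why: Addition–elimination of a phenoxide on a haloquinone (vinylogous acyl substitution) should occur at the bromine-bearing carbon, β to the C4 carbonyl, with loss of bromide, and the flat sp2 electrophile tolerates the two ortho substituents of the nucleophile.

Compound list
1 | thymol (2-isopropyl-5-methylphenol) | Cc1ccc(C(C)C)c(O)c1 | starting material
2 | 4-bromothymol (4-bromo-2-isopropyl-5-methylphenol) | Cc1cc(O)c(C(C)C)cc1Br | intermediate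
3 | 4-methoxythymol (2-isopropyl-4-methoxy-5-methylphenol) | COc1cc(C(C)C)c(O)cc1C | intermediate
4 | 2-chloro-N-methoxy-N-methylacetamide | CON(C)C(=O)CCl | starting material
5 | 2-(2-isopropyl-4-methoxy-5-methylphenoxy)-N-methoxy-N-methylacetamide | COc1cc(C(C)C)c(OCC(=O)N(C)OC)cc1C | intermediate
6 | 2-bromo-3-methylbut-1-ene | C=C(Br)C(C)C | starting material
7 | (3-methylbut-1-en-2-yl)magnesium bromide | C=C([Mg]Br)C(C)C | intermediate (not isolated)
8 | 1-(2-isopropyl-4-methoxy-5-methylphenoxy)-4-methyl-3-methylidenepentan-2-one | COc1cc(C(C)C)c(OCC(=O)C(=C)C(C)C)cc1C | intermediate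
9 | methoxyacetone | COCC(C)=O | starting material
10 | (Z)-1-methoxy-2-(trimethylsilyloxy)prop-1-ene | CO/C=C(/C)O[Si](C)(C)C | intermediate
11 | 7-(2-isopropyl-4-methoxy-5-methylphenoxy)-5-isopropyl-3-methoxy-6-(trimethylsilyloxy)hept-5-en-2-one (racemic, E/Z mixture) | COc1cc(C(C)C)c(OCC(O[Si](C)(C)C)=C(C(C)C)CC(OC)C(C)=O)cc1C | intermediate (not isolated)
12 | 7-(2-isopropyl-4-methoxy-5-methylphenoxy)-5-isopropyl-3-methoxyheptane-2,6-dione (racemic mixture of diastereomers) | COc1cc(C(C)C)c(OCC(=O)C(C(C)C)CC(OC)C(C)=O)cc1C | intermediate (not isolated)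
13 | 2-(2-isopropyl-4-methoxy-5-methylphenoxy)-6-isopropyl-4-methoxy-3-methylcyclohex-2-en-1-one (racemic mixture of cis and trans isomers) | COc1cc(C(C)C)c(OC2=C(C)C(OC)CC(C(C)C)C2=O)cc1C | intermediate
14 | trimethylsilyl dienol ether of 13, double bonds C1=C6 and C2=C3 (ring B numbering), OSiMe3 on C1 (racemic) | COc1cc(C(C)C)c(OC2=C(C)C(OC)CC(C(C)C)=C2O[Si](C)(C)C)cc1C | intermediate (not isolated)
15 | [2-(2-isopropyl-4-methoxy-5-methylphenoxy)-6-isopropyl-4-methoxy-3-methylphenoxy]trimethylsilane | COc1cc(C(C)C)c(Oc2c(C)c(OC)cc(C(C)C)c2O[Si](C)(C)C)cc1C | intermediate (not isolated)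
16 | 2-(2-isopropyl-4-methoxy-5-methylphenoxy)-6-isopropyl-4-methoxy-3-methylphenol | COc1cc(C(C)C)c(Oc2c(C)c(OC)cc(C(C)C)c2O)cc1C | intermediate
17 | 2-bromo-6-isopropyl-4-methoxy-3-methylphenol | COc1cc(C(C)C)c(O)c(Br)c1C | intermediate
18 | 3-bromo-5-isopropyl-2-methylcyclohexa-2,5-diene-1,4-dione | CC1=C(Br)C(=O)C(C(C)C)=CC1=O | intermediate
19 | 3-[2-(2-isopropyl-4-methoxy-5-methylphenoxy)-6-isopropyl-4-methoxy-3-methylphenoxy]-5-isopropyl-2-methylcyclohexa-2,5-diene-1,4-dione | COc1cc(C(C)C)c(Oc2c(C)c(OC)cc(C(C)C)c2OC2=C(C)C(=O)C=C(C(C)C)C2=O)cc1C | target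

Total step count: 10 steps.
Longest linear sequence: 7 steps (steps 1, 2, 3, 4, 6, 7 and 10); steps 5, 8 and 9 are side branches.

Steps most likely to fail

Step 6. The enol silane may deliver carbon through its methyl side if it is regio-impure or scrambles, or the Lewis-acid addition may stall on the α-branched enone, or the aldol may close in the reverse sense. The fallback sets out from 8 and uses a doubly activated donor whose only acidic carbon is the methoxy-bearing one. Commercial methyl 2-methoxy-3-oxobutanoate (COC(C(C)=O)C(=O)OC) would be added to 8 with catalytic K2CO3 in MeCN; this mild base ionises only the β-keto ester. The expected product is methyl 2-acetyl-6-(2-isopropyl-4-methoxy-5-methylphenoxy)-4-isopropyl-2-methoxy-5-oxohexanoate F1. Krapcho dealkoxycarbonylation of F1 (LiCl, wet DMSO, 130 °C) should then return to the route at 12, which is closed to 13 with NaOMe in MeOH as in step 6.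

Step 7. Ionisation of the C4–OMe bond in the silyl dienol ether or in 13 may outrun hydride abstraction, so that ring B aromatises by loss of methanol; any phenol freed early may also be over-oxidised by DDQ. The fallback sets out from 13 and makes the loss of methanol deliberate. TsOH (cat.) in toluene at 60 °C should give 2-(2-isopropyl-4-methoxy-5-methylphenoxy)-6-isopropyl-3-methylphenol F2 by elimination and tautomerisation. NBS in MeCN should brominate para to the free hydroxyl to give 4-bromo-2-(2-isopropyl-4-methoxy-5-methylphenoxy)-6-isopropyl-3-methylphenol F3. Copper-catalysed methoxylation (NaOMe, CuI, DMF/MeOH, 110 °C, as in step 2) then returns to the route at 16.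

Step 10. The electron-rich phenoxide may transfer an electron to the quinone, or add at the unsubstituted quinone carbon, in place of addition–elimination at the C–Br carbon. The fallback sets out from 16, builds ring C around the ether oxygen by the same annulation logic, and comes back to the route at 19:
- Alkylation of 16 with 4 (K2CO3, KI, DMF) should give Weinreb amide 2-[2-(2-isopropyl-4-methoxy-5-methylphenoxy)-6-isopropyl-4-methoxy-3-methylphenoxy]-N-methoxy-N-methylacetamide F4.
- Grignard reagent 7 converts F4 into enone 1-[2-(2-isopropyl-4-methoxy-5-methylphenoxy)-6-isopropyl-4-methoxy-3-methylphenoxy]-4-methyl-3-methylidenepentan-2-one F5.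
- Mukaiyama–Michael addition of commercial 2-(trimethylsilyloxy)propene (TiCl4, CH2Cl2, −78 °C, aqueous work-up) gives 1-aryloxy-3-isopropylheptane-2,6-dione F6.
- NaOMe in MeOH closes F6 to 2-aryloxy-6-isopropyl-3-methylcyclohex-2-en-1-one F7.
- Palladium-catalysed aerobic dehydrogenation (Pd(O2CCF3)2, 2-(dimethylamino)pyridine, TsOH, O2, DMSO, 80 °C) gives 2-aryloxy-6-isopropyl-3-methylphenol F8; acid is harmless here because this ring carries no methoxy group.
- Teuber oxidation of F8 at its free para position with Fremy's salt, (KO3S)2NO, in buffered aqueous acetone should give 19.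

Further compounds
F1 | step 6 | methyl 2-acetyl-6-(2-isopropyl-4-methoxy-5-methylphenoxy)-4-isopropyl-2-methoxy-5-oxohexanoate (mixture of diastereomers) | COc1cc(C(C)C)c(OCC(=O)C(C(C)C)CC(OC)(C(C)=O)C(=O)OC)cc1C
F2 | step 7 | 2-(2-isopropyl-4-methoxy-5-methylphenoxy)-6-isopropyl-3-methylphenol | COc1cc(C(C)C)c(Oc2c(C)ccc(C(C)C)c2O)cc1C
F3 | step 7 | 4-bromo-2-(2-isopropyl-4-methoxy-5-methylphenoxy)-6-isopropyl-3-methylphenol | COc1cc(C(C)C)c(Oc2c(C)c(Br)cc(C(C)C)c2O)cc1C
F4 | step 10 | 2-[2-(2-isopropyl-4-methoxy-5-methylphenoxy)-6-isopropyl-4-methoxy-3-methylphenoxy]-N-methoxy-N-methylacetamide | COc1cc(C(C)C)c(Oc2c(C)c(OC)cc(C(C)C)c2OCC(=O)N(C)OC)cc1C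
F5 | step 10 | 1-[2-(2-isopropyl-4-methoxy-5-methylphenoxy)-6-isopropyl-4-methoxy-3-methylphenoxy]-4-methyl-3-methylidenepentan-2-one | COc1cc(C(C)C)c(Oc2c(C)c(OC)cc(C(C)C)c2OCC(=O)C(=C)C(C)C)cc1C
F6 | step 10 | 1-[2-(2-isopropyl-4-methoxy-5-methylphenoxy)-6-isopropyl-4-methoxy-3-methylphenoxy]-3-isopropylheptane-2,6-dione (racemic) | COc1cc(C(C)C)c(Oc2c(C)c(OC)cc(C(C)C)c2OCC(=O)C(C(C)C)CCC(C)=O)cc1C
F7 | step 10 | 2-[2-(2-isopropyl-4-methoxy-5-methylphenoxy)-6-isopropyl-4-methoxy-3-methylphenoxy]-6-isopropyl-3-methylcyclohex-2-en-1-one (racemic) | COc1cc(C(C)C)c(Oc2c(C)c(OC)cc(C(C)C)c2OC2=C(C)CCC(C(C)C)C2=O)cc1C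
F8 | step 10 | 2-[2-(2-isopropyl-4-methoxy-5-methylphenoxy)-6-isopropyl-4-methoxy-3-methylphenoxy]-6-isopropyl-3-methylphenol | COc1cc(C(C)C)c(Oc2c(C)c(OC)cc(C(C)C)c2Oc2c(C)ccc(C(C)C)c2O)cc1C
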